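The rate constants stand for no real mixture; the rest is arithmetic.

Late in a flask, once substrate is used up, target can do nothing but decay to over-reaction product, so at a fixed temperature [target] then loses the same fraction every second.

all flasks: substrate 2.0 mM; target 0.200 mM; time 3.0 s
- north: at 65 °C until 1.5 s, from then on at 115 °C
- south-east: temperature 115 °C
- south: temperature 65 °C
- west: temperature 90 °C

    substrate + target → side product (k1 = 81.9 /M/s, Ea1 = 40.0 kJ/mol)
    substrate + target → 2 target (k2 = 2410 /M/s, Ea2 = 49.0 kJ/mol)
    target → over-reaction product (k3 = 0.0596 /s, Ea3 = 94.0 kJ/mol)
    substrate → target (k4 = 0.00542 /s, Ea4 = 90.0 kJ/mol)
    (constants at 90 °C)

- in percentages every species weighs as the substrate in it: one side product counts as two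
- all constants are for 90 °C and move with temperature by the activation energies

1. which flask leads in share of target in all that became target or over-reaction product or side product ("all alike" within 1.5 percentage points) (north / south-east / south / west / all alike)
2. share of target in all that became target or over-reaction product or side product, north
3. share of target in all that became target or over-reaction product or side product, south-east
4. share of target in all that became target or over-reaction product or side product, south
5. share of target in all that became target or over-reaction product or side product, west

I count lifetimes of target. The decay constant is 0.0596 /s at 90 °C; with its activation energy it becomes 0.00597 /s at 65 °C and 0.443 /s at 115 °C. At the hot temperature its inverse is 2.26 s: this is the lifetime of target, the time in which [target] falls by a factor e while nothing replenishes it. At 65 °C the lifetime is 168 s. Time spent divided by lifetime gives the lifetimes served, and e to the minus that number is the part of target surviving.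

Target must exist before it can decay, and its growth is autocatalytic: [target] overtakes [substrate] after ln([substrate]/[target]) divided by the rate constant times the sum of the two starting concentrations. At 115 °C that takes 0.153 s, so in south-east I count the whole time, since this is shorter than a lifetime. At 65 °C it takes 1.44 s, which lies close to 1.5 s, so north should enter its hot stage with substrate and target about equal, and I count that whole stage. The uncatalysed step I leave out, since at 90 °C and the starting [target] its rate is far below that of the catalysed one.

A second loss goes to side product. The selectivity factor between the two substrate + target steps is 29.4 at 90 °C, and each side product weighs two, so I take off 6.80% in every flask, although the two activation energies differ by 9.00 kJ/mol.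

| flask | lifetimes served | my share of target |
|---|---|---|
| north | 0.673 | 47.6% |
| south-east | 1.33 | 24.7% |
| south | 0.0179 | 91.6% |
| west | 0.179 | 77.9% |

My leader is south.

The forecast names south, with 49.3% for north, 27% for south-east, 91.7% for south and 80.8% for west, on the ground that “The ranking is therefore set by how long target sits hot”.

The simulation gives 49.3% for north, 27.1% for south-east, 91.8% for south and 80.8% for west, with south ahead. In north the share still stood at 91.1% at 1.56 s, when a fraction 0.7 of the substrate was converted. From there to the end north serves 0.636 hot lifetimes, which by my count takes that share down to 48.3%.

Read north at 8.0 s instead. It has then served 2.89 lifetimes, which gives a share of 5.18%; the computed share is 5.39%.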